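**Plan**
Retrosynthesis: first the sixteen O-benzyl bonds, then the central C4–C8 bond (dimer cation plus dimer nucleophile), then the two outer C4–C8 bonds, so that all four units derive from one monomer, tetra-O-benzyl-(−)-epicatechin; in the monomer the C3 carbinol is traced to the flavan-3-one, ring C is cut at O1–C8a and C2–C3 in one operation, then at C3–C4.
Forward: ring A from 1,3,5-trifluorobenzene (O5 and O7 by SNAr, C4 by formylation); C3–C4 by alkylation of 2-(trimethylsilyl)-1,3-dithiane; ring C by annulation with 3,4-bis(benzyloxy)benzaldehyde (ring B, C2, O1); unmasking and reduction at C3; C4 activation, 1+1 then 2+2 chain assembly; hydrogenolysis.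
Enabling feature: C3 is an oxygen-bearing carbon that can be carried as a dithiane-masked acyl carbanion held on silicon, and C8a of ring A is meta to both O5 and O7, so a fluoride on C8a is displaced by the C2 alkoxide; the fluoride set free is the species that releases the next C3 carbanion from silicon.
Stereochemistry: C2 and C3 of all four units come from one asymmetric hydrogenation of the racemic flavan-3-one under dynamic kinetic resolution (C2 epimerises α to the C3 carbonyl; cis hydride delivery); each C4 is set in the couplings by attack of C8 trans to the axial 3-OH (4β).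

Key step: step 6

Remark: flavan numbering is used throughout (O1, C2, C3, C4, C5 to C8, C8a; ring A is the benzo ring, ring B the aryl group on C2, ring C the pyran); the target is the linear tetramer of (−)-epicatechin in which all three interflavan bonds are 4β→8.
Assumption: the sense of induction in step 8 is assigned by analogy with 2-aryl- and 2-alkoxy-cyclohexanones; if a test reduction shows the opposite sense, the mirror-image complex RuCl2[(R)-xylbinap][(R)-daipen] is used with no other change.

Step 1
Reactants: 1 1,3,5-trifluorobenzene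
Product: 3 1,3-bis(benzyloxy)-5-fluorobenzene, via 1-(benzyloxy)-3,5-difluorobenzene 2 (not isolated)
Conditions: BnOH (2.1 equiv), NaH (2.2 equiv), NMP, 0 °C then 90 °C
Reagents that add atoms: benzyl alcohol, OCc1ccccc1
Why: Two successive nucleophilic aromatic substitutions by sodium benzyloxide should stop after the second one, because each benzyloxy group raises the barrier for the next displacement, so the third fluoride (the later C8a leaving group) is kept.

Step 2
Reactants: 3 1,3-bis(benzyloxy)-5-fluorobenzene
Product: 5 2,4-bis(benzyloxy)-6-fluorobenzaldehyde, via aryl iminium dichlorophosphate 4 (not isolated)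
Conditions: POCl3, DMF, 0 °C then 60 °C; then cold aq NaOH
Reagents that add atoms: N,N-dimethylformamide, CN(C)C=O; water, O
Why: Vilsmeier–Haack formylation should occur para to one benzyloxy group and ortho to the other at the position flanked by the small fluorine, which is less hindered than the position between the two benzyloxy groups (the minor regioisomer would be removed by crystallisation).

Step 3
Reactants: 5 2,4-bis(benzyloxy)-6-fluorobenzaldehyde
Product: 6 [2,4-bis(benzyloxy)-6-fluorophenyl]methanol
Conditions: NaBH4, THF/MeOH, 0 °C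
Reagents that add atoms: none
Why: Borohydride reduction of the aldehyde leaves the aryl fluoride and the benzyl ethers untouched.

Step 4
Reactants: 6 [2,4-bis(benzyloxy)-6-fluorophenyl]methanol
Product: 7 1,5-bis(benzyloxy)-2-(bromomethyl)-3-fluorobenzene
Conditions: CBr4, PPh3, CH2Cl2, 0 °C; used without purification
Reagents that add atoms: tetrabromomethane, BrC(Br)(Br)Br
Why: The Appel reaction converts the benzylic alcohol into the bromide under neutral conditions, which suits this electron-rich and therefore labile benzyl bromide.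

Step 5
Reactants: 7 1,5-bis(benzyloxy)-2-(bromomethyl)-3-fluorobenzene; 8 2-(trimethylsilyl)-1,3-dithiane
Product: 10 2-{[2,4-bis(benzyloxy)-6-fluorophenyl]methyl}-2-(trimethylsilyl)-1,3-dithiane, via 2-lithio-2-(trimethylsilyl)-1,3-dithiane 9 (not isolated)
Conditions: 8, n-BuLi, THF, −30 °C; then 7, −78 °C to −30 °C
Reagents that add atoms: none
Why: Corey–Seebach alkylation of the preformed lithio silyl dithiane with the reactive benzylic bromide forms C3–C4, and because the carbanion is fully formed before 7 is added no alkyllithium meets the acidic ring-A C–H between fluorine and benzyloxy.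

Step 6
Reactants: 10 2-{[2,4-bis(benzyloxy)-6-fluorophenyl]methyl}-2-(trimethylsilyl)-1,3-dithiane; 11 3,4-bis(benzyloxy)benzaldehyde
Product: 14 (±)-5,7-bis(benzyloxy)-2-[3,4-bis(benzyloxy)phenyl]spiro[chromane-3,2'-[1,3]dithiane], via carbinol trimethylsilyl ether 12 (not isolated), via cesium alkoxide 13 (not isolated)
Conditions: CsF (0.3 equiv, dried), 18-crown-6 (0.3 equiv), 4 Å molecular sieves, THF/DMPU, 0 °C to 20 °C, then 70 °C
Reagents that add atoms: none
Why: Proposed new method: fluoride cleaves the C3–SiMe3 bond of 10 and releases the dithiane-stabilised C3 carbanion (a masked acyl anion), which adds to the aldehyde carbon of 11 and so joins two carbons that are both electrophilic at their natural oxidation level (C2–C3); the alkoxide is silylated by further 10 (silyl ether 12), is set free again by fluoride as cesium alkoxide 13, and closes ring C by 6-exo-trig addition of O1 to C8a and loss of fluoride from the Meisenheimer adduct, so that each ring closure returns the fluoride that starts the next C–Si cleavage and the only by-product is Me3SiF. The closest known reaction types are the Lewis-base-catalysed 1,2-addition of 2-silyl-1,3-dithianes to aldehydes and the alkoxide SNAr closure of chromans onto 3,5-dialkoxyfluoroarenes, and their coupling through a shared fluoride is the new element. C8a is meta to both O5 and O7, so the ring-A oxygens do not push electron density onto the carbon under attack, and the spiro dithiane at C3 favours closure through the gem-disubstituent effect. The new stereocenter C2 is formed without control (racemic 14) on purpose, since it becomes epimerisable after step 7 and is fixed together with C3 in step 8. The step needs carbonyl addition to win over protonation of the carbanion (dried CsF, molecular sieves, a non-enolisable aldehyde, DMPU in place of an electrophilic amide solvent) and O-arylation only at C8a, which is secured because C8a carries the only fluoride and benzyl ethers are inert to alkoxide.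

Step 7
Reactants: 14 (±)-5,7-bis(benzyloxy)-2-[3,4-bis(benzyloxy)phenyl]spiro[chromane-3,2'-[1,3]dithiane]
Product: 15 (±)-5,7-bis(benzyloxy)-2-[3,4-bis(benzyloxy)phenyl]chroman-3-one
Conditions: MeI (excess), CaCO3, MeCN/THF/H2O, 45 °C
Reagents that add atoms: water, O
Why: Alkylative hydrolysis of the dithioketal is non-oxidative and buffered, so the electron-rich rings, the benzyl ethers and the aryl ether of ring C should survive while the C3 carbonyl is unmasked.

Step 8
Reactants: 15 (±)-5,7-bis(benzyloxy)-2-[3,4-bis(benzyloxy)phenyl]chroman-3-one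
Product: 16 (2R,3R)-5,7-bis(benzyloxy)-2-[3,4-bis(benzyloxy)phenyl]chroman-3-ol (5,7,3',4'-tetra-O-benzyl-(−)-epicatechin)
Conditions: RuCl2[(S)-xylbinap][(S)-daipen] (cat.), KOtBu (cat.), H2 (10 atm), iPrOH/THF, 25 °C
Reagents that add atoms: none
Why: In this Noyori-type asymmetric ketone hydrogenation under dynamic kinetic resolution, KOtBu equilibrates the C2 epimers of 15 through the enolate (C2–H is α to the carbonyl and benzylic), the chiral ruthenium hydride should reduce the (2R) ketone faster (catalyst control of C2), and hydride delivery to the face opposite the equatorial ring-B aryl group gives the axial 3-OH, that is the 2,3-cis (2R,3R) alcohol (substrate control of C3 relative to C2).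

Step 9
Reactants: 16 5,7,3',4'-tetra-O-benzyl-(−)-epicatechin
Product: 17 5,7,3',4'-tetra-O-benzyl-4β-(2-ethoxyethoxy)-(−)-epicatechin
Conditions: DDQ (1.5 equiv), 2-ethoxyethanol (5 equiv), CH2Cl2, 20 °C
Reagents that add atoms: 2-ethoxyethanol, CCOCCO
Why: DDQ abstracts hydride from the benzylic C4, which is activated by the ortho and para oxygens of ring A, and the alcohol should add to the cation trans to the axial 3-OH to give the 4β ether.

Step 10
Reactants: 17 5,7,3',4'-tetra-O-benzyl-4β-(2-ethoxyethoxy)-(−)-epicatechin; 16 5,7,3',4'-tetra-O-benzyl-(−)-epicatechin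
Product: 18 5,7,3',4'-tetra-O-benzyl-(−)-epicatechin-(4β→8)-5,7,3',4'-tetra-O-benzyl-(−)-epicatechin (octa-O-benzyl epicatechin dimer)
Conditions: 16 (4 equiv, excess recovered), TMSOTf (0.5 equiv), CH2Cl2, −78 °C
Reagents that add atoms: none
Why: TMSOTf ionises the C4 ether to the ring-A-stabilised benzylic cation, which should be attacked by C8 of 16 (the most nucleophilic and least hindered ring-A position) from the face trans to the 3-OH, while the excess of 16 suppresses self-condensation of 17.

Step 11
Reactants: 18 octa-O-benzyl epicatechin dimer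
Product: 19 octa-O-benzyl epicatechin dimer bearing a 4β-(2-ethoxyethoxy) group on C4 of the lower unit
Conditions: DDQ (1.2 equiv), 2-ethoxyethanol (5 equiv), CH2Cl2, 20 °C
Reagents that add atoms: 2-ethoxyethanol, CCOCCO
Why: The same benzylic oxidation as in step 9 should take the C4 methylene of the lower unit first, because the C4–H of the upper unit is a hindered methine whose cation cannot become coplanar with its two flanking aryl rings.

Step 12
Reactants: 19 octa-O-benzyl epicatechin dimer bearing a 4β-(2-ethoxyethoxy) group on C4 of the lower unit; 18 octa-O-benzyl epicatechin dimer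
Product: 20 hexadeca-O-benzyl all-(4β→8) epicatechin tetramer (every phenolic oxygen benzylated; the four 3-OH groups free)
Conditions: 18 (3 equiv, excess recovered), TMSOTf (0.5 equiv), CH2Cl2, −78 °C
Reagents that add atoms: none
Why: The dimeric C4 cation from 19 should be captured by the only unsubstituted C8 of 18 (that of its upper unit) trans to the neighbouring 3-OH, which forms the central 4β→8 bond in the same way as in step 10.

Step 13
Reactants: 20 hexadeca-O-benzyl all-(4β→8) epicatechin tetramer
Product: 21 (−)-epicatechin-(4β→8)-(−)-epicatechin-(4β→8)-(−)-epicatechin-(4β→8)-(−)-epicatechin (the target tetramer)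
Conditions: H2 (1 atm), Pd(OH)2/C, THF/MeOH/H2O, 20 °C; filtration; lyophilisation
Reagents that add atoms: none
Why: Hydrogenolysis cleaves all sixteen benzyl ethers under neutral conditions that leave the acid-labile interflavan bonds and every stereocenter intact.

**Compound list**
1 | 1,3,5-trifluorobenzene | Fc1cc(F)cc(F)c1 | starting material
2 | 1-(benzyloxy)-3,5-difluorobenzene | Fc1cc(F)cc(OCc2ccccc2)c1 | intermediate (not isolated)
3 | 1,3-bis(benzyloxy)-5-fluorobenzene | Fc1cc(OCc2ccccc2)cc(OCc2ccccc2)c1 | intermediate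
4 | N-{[2,4-bis(benzyloxy)-6-fluorophenyl]methylidene}-N-methylmethanaminium dichlorophosphate | C[N+](C)=Cc1c(F)cc(OCc2ccccc2)cc1OCc2ccccc2.[O-]P(=O)(Cl)Cl | intermediate (not isolated)
5 | 2,4-bis(benzyloxy)-6-fluorobenzaldehyde | O=Cc1c(F)cc(OCc2ccccc2)cc1OCc2ccccc2 | intermediate
6 | [2,4-bis(benzyloxy)-6-fluorophenyl]methanol | OCc1c(F)cc(OCc2ccccc2)cc1OCc2ccccc2 | intermediate
7 | 1,5-bis(benzyloxy)-2-(bromomethyl)-3-fluorobenzene | BrCc1c(F)cc(OCc2ccccc2)cc1OCc2ccccc2 | intermediate
8 | 2-(trimethylsilyl)-1,3-dithiane | C[Si](C)(C)C1SCCCS1 | starting material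
9 | 2-lithio-2-(trimethylsilyl)-1,3-dithiane | [Li]C1([Si](C)(C)C)SCCCS1 | intermediate (not isolated)
10 | 2-{[2,4-bis(benzyloxy)-6-fluorophenyl]methyl}-2-(trimethylsilyl)-1,3-dithiane | C[Si](C)(C)C1(Cc2c(F)cc(OCc3ccccc3)cc2OCc2ccccc2)SCCCS1 | intermediate
11 | 3,4-bis(benzyloxy)benzaldehyde | O=Cc1ccc(OCc2ccccc2)c(OCc2ccccc2)c1 | starting material
12 | (±)-{[3,4-bis(benzyloxy)phenyl](2-{[2,4-bis(benzyloxy)-6-fluorophenyl]methyl}-1,3-dithian-2-yl)methoxy}trimethylsilane | C[Si](C)(C)OC(c1ccc(OCc2ccccc2)c(OCc2ccccc2)c1)C1(Cc2c(F)cc(OCc3ccccc3)cc2OCc2ccccc2)SCCCS1 | intermediate (not isolated)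
13 | (±)-cesium [3,4-bis(benzyloxy)phenyl](2-{[2,4-bis(benzyloxy)-6-fluorophenyl]methyl}-1,3-dithian-2-yl)methanolate | [Cs+].[O-]C(c1ccc(OCc2ccccc2)c(OCc2ccccc2)c1)C1(Cc2c(F)cc(OCc3ccccc3)cc2OCc2ccccc2)SCCCS1 | intermediate (not isolated)
14 | (±)-5,7-bis(benzyloxy)-2-[3,4-bis(benzyloxy)phenyl]spiro[chromane-3,2'-[1,3]dithiane] | c1ccccc1COc1cc(OCc3ccccc3)c2c(c1)OC(c1ccc(OCc3ccccc3)c(OCc3ccccc3)c1)C1(SCCCS1)C2 | intermediate
15 | (±)-5,7-bis(benzyloxy)-2-[3,4-bis(benzyloxy)phenyl]chroman-3-one | c1ccccc1COc1cc(OCc3ccccc3)c2c(c1)OC(c1ccc(OCc3ccccc3)c(OCc3ccccc3)c1)C(=O)C2 | intermediate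
16 | (2R,3R)-5,7-bis(benzyloxy)-2-[3,4-bis(benzyloxy)phenyl]chroman-3-ol (5,7,3',4'-tetra-O-benzyl-(−)-epicatechin) | c1ccccc1COc1cc(OCc3ccccc3)c2c(c1)O[C@H](c1ccc(OCc3ccccc3)c(OCc3ccccc3)c1)[C@H](O)C2 | intermediate
17 | 5,7,3',4'-tetra-O-benzyl-4β-(2-ethoxyethoxy)-(−)-epicatechin (2,3-cis, 3,4-trans) | c1ccccc1COc1cc(OCc3ccccc3)c2c(c1)O[C@H](c1ccc(OCc3ccccc3)c(OCc3ccccc3)c1)[C@H](O)[C@H]2OCCOCC | intermediate
18 | octa-O-benzyl epicatechin dimer [tetra-O-benzyl-epicatechin-(4β→8)-tetra-O-benzyl-epicatechin] | c1ccccc1COc1cc(OCc3ccccc3)c2c(c1)O[C@H](c1ccc(OCc3ccccc3)c(OCc3ccccc3)c1)[C@H](O)[C@H]2c1c(OCc3ccccc3)cc(OCc3ccccc3)c2c1O[C@H](c1ccc(OCc3ccccc3)c(OCc3ccccc3)c1)[C@H](O)C2 | intermediate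
19 | octa-O-benzyl epicatechin dimer with a 4β-(2-ethoxyethoxy) group on C4 of the lower unit | c1ccccc1COc1cc(OCc3ccccc3)c2c(c1)O[C@H](c1ccc(OCc3ccccc3)c(OCc3ccccc3)c1)[C@H](O)[C@H]2c1c(OCc3ccccc3)cc(OCc3ccccc3)c2c1O[C@H](c1ccc(OCc3ccccc3)c(OCc3ccccc3)c1)[C@H](O)[C@H]2OCCOCC | intermediate
20 | hexadeca-O-benzyl all-(4β→8) epicatechin tetramer | c1ccccc1COc1cc(OCc3ccccc3)c2c(c1)O[C@H](c1ccc(OCc3ccccc3)c(OCc3ccccc3)c1)[C@H](O)[C@H]2c1c(OCc3ccccc3)cc(OCc3ccccc3)c2c1O[C@H](c1ccc(OCc3ccccc3)c(OCc3ccccc3)c1)[C@H](O)[C@H]2c1c(OCc3ccccc3)cc(OCc3ccccc3)c2c1O[C@H](c1ccc(OCc3ccccc3)c(OCc3ccccc3)c1)[C@H](O)[C@H]2c1c(OCc3ccccc3)cc(OCc3ccccc3)c2c1O[C@H](c1ccc(OCc3ccccc3)c(OCc3ccccc3)c1)[C@H](O)C2 | intermediate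
21 | (−)-epicatechin-(4β→8)-(−)-epicatechin-(4β→8)-(−)-epicatechin-(4β→8)-(−)-epicatechin (the target tetramer) | Oc1cc(O)c2c(c1)O[C@H](c1ccc(O)c(O)c1)[C@H](O)[C@H]2c1c(O)cc(O)c2c1O[C@H](c1ccc(O)c(O)c1)[C@H](O)[C@H]2c1c(O)cc(O)c2c1O[C@H](c1ccc(O)c(O)c1)[C@H](O)[C@H]2c1c(O)cc(O)c2c1O[C@H](c1ccc(O)c(O)c1)[C@H](O)C2 | target

**Step count and risks**
Total steps: 13. Longest linear sequence: 13 steps (1 → 3 → 5 → 6 → 7 → 10 → 14 → 15 → 16 → 17 → 18 → 19 → 20 → 21).

Steps most likely to fail:

Step 6 (Proposed new method). The fluoride-released C3 carbanion, or its silicate, may be protonated or may fail to transfer to the aldehyde, since a 2-alkyl dithianyl group leaves silicon less readily than the parent. Fluoride turnover may also stall at the silyl ether stage. The fallback replaces the fluoride relay by stoichiometric transmetalation and a separate ring closure, all known chemistry. It sets out from 7: alkylation of the LDA-deprotonated known reagent 2-(tributylstannyl)-1,3-dithiane (THF, −78 °C) should give 2-{[2,4-bis(benzyloxy)-6-fluorophenyl]methyl}-2-(tributylstannyl)-1,3-dithiane F1. Tin–lithium exchange (n-BuLi, THF, −78 °C), which is faster than metalation of ring A, followed by addition of 11 and aqueous quench, should give the racemic carbinol [3,4-bis(benzyloxy)phenyl](2-{[2,4-bis(benzyloxy)-6-fluorophenyl]methyl}-1,3-dithian-2-yl)methanol F2. KH in DMF (0 to 20 °C) then closes ring C by SNAr at C8a, and the route is rejoined at 14.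

Step 8. Epimerisation of C2 may be slower than hydrogenation, or the catalyst may discriminate the two ketone enantiomers or the two carbonyl faces poorly, which would erode enantiomeric purity or cis selectivity. The fallback uses resolution in place of asymmetric catalysis. It sets out from 15: LiBH(s-Bu)3 (THF, −78 °C) should deliver hydride to the less hindered face and give the racemic 2,3-cis alcohol, (±)-5,7,3',4'-tetra-O-benzyl-epicatechin F3. Preparative chromatography on a chiral stationary phase then separates the (2R,3R) antipode, which is 16. The (2S,3S) antipode is oxidised back to the ketone with Dess–Martin periodinane and, after base-mediated racemisation, re-enters as 15.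

Step 11. Hydride abstraction may lose site selectivity (attack at the interflavan C4–H or over-oxidation), and the dimeric electrophile may self-condense through its own free C8 in step 12. The fallback uses linear top-down chain extension in place of the 2+2 union. It sets out from 18, used in excess and recovered: coupling with the monomeric electrophile 17 (TMSOTf, CH2Cl2, −78 °C) should give the protected trimer, dodeca-O-benzyl epicatechin-(4β→8)-epicatechin-(4β→8)-epicatechin F4. A second coupling of F4 with 17 under the same conditions gives 20, so the only C4 electrophile needed is monomeric 17 and steps 11 and 12 are bypassed.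

**Further compounds**
F1 | step 6 | 2-{[2,4-bis(benzyloxy)-6-fluorophenyl]methyl}-2-(tributylstannyl)-1,3-dithiane | CCCC[Sn](CCCC)(CCCC)C1(Cc2c(F)cc(OCc3ccccc3)cc2OCc2ccccc2)SCCCS1
F2 | step 6 | (±)-[3,4-bis(benzyloxy)phenyl](2-{[2,4-bis(benzyloxy)-6-fluorophenyl]methyl}-1,3-dithian-2-yl)methanol | OC(c1ccc(OCc2ccccc2)c(OCc2ccccc2)c1)C1(Cc2c(F)cc(OCc3ccccc3)cc2OCc2ccccc2)SCCCS1
F3 | step 8 | (±)-cis-5,7-bis(benzyloxy)-2-[3,4-bis(benzyloxy)phenyl]chroman-3-ol (racemate, both antipodes written) | c1ccccc1COc1cc(OCc3ccccc3)c2c(c1)O[C@H](c1ccc(OCc3ccccc3)c(OCc3ccccc3)c1)[C@H](O)C2.c1ccccc1COc1cc(OCc3ccccc3)c2c(c1)O[C@@H](c1ccc(OCc3ccccc3)c(OCc3ccccc3)c1)[C@@H](O)C2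
F4 | step 11 | dodeca-O-benzyl epicatechin trimer [tetra-O-benzyl-epicatechin-(4β→8)-tetra-O-benzyl-epicatechin-(4β→8)-tetra-O-benzyl-epicatechin] | c1ccccc1COc1cc(OCc3ccccc3)c2c(c1)O[C@H](c1ccc(OCc3ccccc3)c(OCc3ccccc3)c1)[C@H](O)[C@H]2c1c(OCc3ccccc3)cc(OCc3ccccc3)c2c1O[C@H](c1ccc(OCc3ccccc3)c(OCc3ccccc3)c1)[C@H](O)[C@H]2c1c(OCc3ccccc3)cc(OCc3ccccc3)c2c1O[C@H](c1ccc(OCc3ccccc3)c(OCc3ccccc3)c1)[C@H](O)C2
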